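**Retrosynthetic overview**

1. The route rests on ring B of the drimane core: the methyl-bearing quaternary C10 is bonded to C9 (which carries C11H2–O–coumarin) and to ring-fusion C5, whose neighbour C6 is the enone carbonyl (C6=O, C7=C8–CH3). This pattern is what a [3,3] shift in a bicyclo[2.2.2]octenone made from 2-methoxy-4-methylphenol delivers.
2. Late disconnections: the C6 enone from its allylic alcohol; the C11–O–aryl bond by Mitsunobu reaction with umbelliferone; the 3α-carbinol from a C3 ketone; C9–H/C11–OH from hydroboration of an exocyclic C9=C11 alkene.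
3. Key disconnection: C9–C10, by anionic oxy-Cope rearrangement of a bicyclo[2.2.2]octenyl allenyl carbinol. It closes ring B, releases ring A (the cyclohexene of the bicycle) and gives a cis-decalin dienolate that is trapped as its triflate.
4. The carbinol comes from SE2′ addition of a but-2-ynyl indium reagent to the bicyclic ketone. That ketone is the inverse-demand Diels–Alder adduct of the masked o-benzoquinone with the isobutenyl ether of (S)-1-phenylethanol (C3–O, C4 gem-dimethyl, C6 ketal and C10 methyl in place).
5. Ring order: bicyclo[2.2.2]octenone (ring A plus a two-carbon bridge) first, then ring B by the [3,3] shift; the coumarin is attached in the penultimate step.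

Key step: step 5

Convention: drimane numbering is used throughout and β is the face of the C10 methyl, so H5, H9 and the C3 hydroxyl of the target are α. In bicycles 7 and 9 the drimane numbers are C7 (carbonyl/carbinol), C6 (ketal), C2 and C5 (bridgeheads), C1=C10 (alkene), C3 (ether carbon) and C4 (CMe2).
Assumption: the two endo adducts of step 3 differ in the bridgehead configuration and are separable as diastereomers; the one drawn as 7 is carried on.

**Route**

Step 1
Reactants: 1 (S)-1-phenylethanol; 2 3-chloro-2-methylprop-1-ene
Product: 3 (S)-1-phenylethyl 2-methylallyl ether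
Conditions: NaH, DMF, 0 °C; then 2, cat. Bu4NI, rt
Reagents that add atoms: none
Why: Williamson ether synthesis, in which the sodium alkoxide displaces the allylic chloride by SN2 at the CH2 group, so the carbinol stereocentre is not touched and stays (S).

Step 2
Reactants: 3 (S)-1-phenylethyl 2-methylallyl ether
Product: 4 (S)-1-phenylethyl 2-methylprop-1-enyl ether
Conditions: KOtBu (0.3 equiv), DMSO, 60 °C
Reagents that add atoms: none
Why: Base-mediated allyl-to-enol ether isomerisation (prototropic shift through the oxyallyl anion) moves the double bond into conjugation with oxygen; the isobutenyl ether has no E/Z isomers and the benzylic C–H is too weakly acidic to racemise.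

Step 3
Reactants: 5 2-methoxy-4-methylphenol; 4 (S)-1-phenylethyl 2-methylprop-1-enyl ether
Product: 7 3,3-dimethoxy-5,8,8-trimethyl-7-[(1S)-1-phenylethoxy]bicyclo[2.2.2]oct-5-en-2-one (ether oxygen on C7 syn to the C5=C6 bridge), via masked o-benzoquinone 6 (not isolated)
Conditions: PhI(OAc)2 added slowly, 4 (5 equiv, excess recovered), NaHCO3, MeOH, 0 °C → rt; chromatographic separation of the endo diastereomers
Reagents that add atoms: methanol, CO
Why: Oxidative dearomatisation gives the 6,6-dimethoxycyclohexadienone, which acts as the electron-poor diene in an inverse-demand Diels–Alder reaction: the nucleophilic CMe2 carbon of the enol ether bonds to the diene terminus next to the ketal and the O-bearing carbon to the terminus next to the carbonyl, endo (ether syn to the new alkene) as is known for such dienones with enol ethers, while the bridgehead configuration depends on the diene face attacked, which the 1-phenylethyl group is expected to bias only modestly, hence the separation.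

Step 4
Reactants: 7 bicyclic ketone; 8 1-bromobut-2-yne
Product: 9 2-(buta-2,3-dien-2-yl)-3,3-dimethoxy-5,8,8-trimethyl-7-[(1S)-1-phenylethoxy]bicyclo[2.2.2]oct-5-en-2-ol (allenyl group syn to the C5=C6 bridge)
Conditions: In powder, 8 (3 equiv), NaI, DMF, rt
Reagents that add atoms: none
Why: Barbier-type indium-mediated addition, in which the γ-substituted propargylindium reacts by SE2′ so that its methyl-bearing carbon bonds to the strained, ketal-activated carbonyl and the allenyl carbinol results; attack on the carbonyl face syn to the sp2 bridge (smaller than the CH(OR)–CMe2 bridge) sets the carbinol centre with the allenyl group over the alkene.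

Step 5
Reactants: 9 bicyclo[2.2.2]octenyl allenyl carbinol
Product: 12 6,6-dimethoxy-3β-[(1S)-1-phenylethoxy]-5β-drima-1,7,9(11)-trien-7-yl trifluoromethanesulfonate (cis-decalin), via potassium alkoxide 10 (not isolated), via potassium dienolate 11 (not isolated)
Conditions: KHMDS, 18-crown-6, THF, −78 → 0 °C; then PhNTf2, −78 °C → rt
Reagents that add atoms: N-phenylbis(trifluoromethanesulfonimide), O=S(=O)(N(c1ccccc1)S(=O)(=O)C(F)(F)F)C(F)(F)F
Why: Anionic oxy-Cope rearrangement (closest precedent: the alkoxide-accelerated [3,3] shift of 2-vinylbicyclo[2.2.2]oct-5-en-2-ols to cis-decalin enolates, and of acyclic allenyl vinyl carbinols to dienones): KHMDS gives alkoxide 10, whose 1,5-diene C9=C8–C7(O⁻)–C2–C1=C10 is held in a boat by the bicycle, and the concerted shift forms C9–C10, breaks the C2–C7 bridge bond and releases the strain of the bicycle into the delocalised dienolate 11. Ring B (C5–C6–C7–C8–C9–C10) is closed by the new C9–C10 σ bond in a suprafacial sigmatropic mode through a six-centre boat transition state, and ring A is the cyclohexene of the bicycle, set free with C1=C2 when C2–C7 breaks. The one new stereocentre, C10, is fixed by the bicycle: C9 can reach only the alkene face that looks at the C6–C7 bridge, so the C10 methyl falls cis to H5 (cis-decalin) and cis to the C3 ether, in the absolute sense given by the diastereomer chosen in step 3. The step needs the allenyl group syn to C1=C10 (secured in step 4) and reaction of the proximal allene π bond only; the sp-hybridised C9 has no inside substituent to clash with C5/C6 or to eclipse the C10 methyl, and the orthogonal π bond survives as C9=C11. The potassium dienolate is sulfonylated at oxygen by PhNTf2, its carbon termini C8 and C11 being hindered or soft, which fixes the diene and marks C7 for reduction.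

Step 6
Reactants: 12 dienyl triflate
Product: 13 6,6-dimethoxy-3β-[(1S)-1-phenylethoxy]-5β-drima-1,7,9(11)-triene
Conditions: Pd(OAc)2 (5 mol %), PPh3, HCO2H, Et3N, DMF, 60 °C
Reagents that add atoms: none
Why: Palladium-catalysed formate reduction of an enol triflate (oxidative addition, formate exchange, decarboxylation, C–H reductive elimination) replaces C7–OTf by C7–H, as established for dienyl triflates, and leaves the diene, the ketal and the allylic ether alone.

Step 7
Reactants: 13 diene ketal
Product: 15 3β-[(1S)-1-phenylethoxy]-5α-drima-1,7,9(11)-trien-6-one (trans-decalin), via cis-fused dienone 14 (not isolated)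
Conditions: PPTS, acetone–H2O, rt; then crude 14, KOtBu (0.2 equiv), t-BuOH–THF, rt
Reagents that add atoms: water, O
Why: Mild acid hydrolysis of the allylic dimethyl ketal gives the cis-fused dienone, and enolisation at C5 (the only α-hydrogen) with a non-nucleophilic base then equilibrates the ring fusion to the trans-decalin, expected to be the more stable isomer as in the 5α-6-ketones of the steroid and 6-oxodrimane series, so H5 becomes α.

Step 8
Reactants: 15 trans-fused dienone
Product: 16 3β-[(1S)-1-phenylethoxy]-5α-drima-1,7,9(11)-trien-6β-ol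
Conditions: NaBH4, CeCl3·7H2O, MeOH, −78 → 0 °C
Reagents that add atoms: none
Why: Luche reduction gives 1,2-reduction of the dienone, the hydride arriving on the α face away from the syn-axial C10 and C4β methyls, so the alcohol is 6β (axial); this centre only masks the ketone and is oxidised again later.

Step 9
Reactants: 16 dienol
Product: 18 3β-[(1S)-1-phenylethoxy]drima-1,7-diene-6β,11-diol (9α-H), via C11 alkylborane 17 (not isolated)
Conditions: 9-BBN (3 equiv), THF, 0 °C → rt; then aq. NaOH, H2O2, 0 °C
Reagents that add atoms: hydrogen peroxide, OO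
Why: Hydroboration–oxidation, in which 9-BBN adds to the exocyclic 1,1-disubstituted alkene (boron on C11) far faster than to the trisubstituted C7=C8 or the hindered cis-disubstituted C1=C2 bond and delivers hydrogen to C9 from the α face opposite the adjacent axial C10 methyl, which sets H9 α and C11 equatorial.

Step 10
Reactants: 18 diol
Product: 19 11-(tert-butyldimethylsilyloxy)-3β-[(1S)-1-phenylethoxy]drima-1,7-dien-6β-ol
Conditions: TBSCl, imidazole, DMF, 0 °C
Reagents that add atoms: tert-butyldimethylsilyl chloride, CC(C)(C)[Si](C)(C)Cl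
Why: Silylation is selective for the primary C11 hydroxyl because the axial 6β hydroxyl lies between two syn-axial methyls and is too hindered to react.

Step 11
Reactants: 19 silyl ether
Product: 20 11-(tert-butyldimethylsilyloxy)drim-7-ene-3β,6β-diol
Conditions: H2 (1 atm), Pd(OH)2/C, EtOAc, rt
Reagents that add atoms: none
Why: Heterogeneous catalytic hydrogenation saturates the cis-disubstituted C1=C2 bond and hydrogenolyses the benzylic C–O bond of the auxiliary (lost as ethylbenzene, C3 configuration untouched), while the hindered trisubstituted C7=C8 bond and the silyl ether are expected to survive under these mild conditions.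

Step 12
Reactants: 20 3β,6β-diol
Product: 21 11-(tert-butyldimethylsilyloxy)drim-7-ene-3,6-dione
Conditions: Dess–Martin periodinane, CH2Cl2, rt
Reagents that add atoms: none
Why: Dess–Martin oxidation converts both secondary alcohols to carbonyls (C3 ketone, C6 enone) without base, so H5 and the γ-hydrogen at C9 are not epimerised and the silyl ether is not eliminated.

Step 13
Reactants: 21 dione
Product: 23 11-(tert-butyldimethylsilyloxy)drim-7-ene-3α,6β-diol, via 3α-hydroxy enone 22 (not isolated)
Conditions: L-Selectride, THF, −78 °C; then MeOH, CeCl3·7H2O, NaBH4, −78 → 0 °C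
Reagents that add atoms: none
Why: The bulky L-Selectride adds to the C3 ketone from the equatorial direction, as is known for 4,4-dimethyl-3-ketones of trans-decalins, and gives the axial 3α alcohol, after which Luche reduction in the same flask returns the hindered C6 enone to the 6β allylic alcohol (α-face attack as in step 8), so that no carbonyl acidifies H9 in the next two steps.

Step 14
Reactants: 23 silyl ether diol
Product: 24 drim-7-ene-3α,6β,11-triol
Conditions: TBAF, THF, rt
Reagents that add atoms: none
Why: Fluoride-induced Si–O cleavage frees the primary alcohol, and with no carbonyl in the molecule the basic fluoride cannot cause β- or vinylogous elimination.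

Step 15
Reactants: 24 triol; 25 umbelliferone
Product: 26 7-[(3α,6β-dihydroxydrim-7-en-11-yl)oxy]-2H-chromen-2-one
Conditions: PPh3, DIAD, THF, 0 °C → rt
Reagents that add atoms: none
Why: Mitsunobu etherification, in which the primary C11 alcohol is activated as its oxyphosphonium ion and displaced by the acidic phenol (SN2 at a CH2 group, no stereocentre involved), the two axial secondary hydroxyls being too hindered to be activated.

Step 16
Reactants: 26 aryl ether diol
Product: 27 ferocaulidin
Conditions: activated MnO2 (large excess), CH2Cl2, rt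
Reagents that add atoms: none
Why: Manganese dioxide oxidation is selective for the allylic C6 alcohol over the saturated 3α alcohol and the coumarin, and forming the enone last under neutral conditions avoids vinylogous elimination of the aryloxy group from C11.

**Compound list**

1 | (S)-1-phenylethanol | C[C@H](O)c1ccccc1 | starting material
2 | 3-chloro-2-methylprop-1-ene | C=C(C)CCl | starting material
3 | (S)-1-phenylethyl 2-methylallyl ether | C=C(C)CO[C@@H](C)c1ccccc1 | intermediate
4 | (S)-1-phenylethyl 2-methylprop-1-enyl ether | CC(C)=CO[C@@H](C)c1ccccc1 | intermediate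
5 | 2-methoxy-4-methylphenol | Cc1ccc(O)c(OC)c1 | starting material
6 | 6,6-dimethoxy-4-methylcyclohexa-2,4-dien-1-one (masked o-benzoquinone, not isolated) | CC1=CC(OC)(OC)C(=O)C=C1 | intermediate
7 | 3,3-dimethoxy-5,8,8-trimethyl-7-[(1S)-1-phenylethoxy]bicyclo[2.2.2]oct-5-en-2-one, ether syn to C5=C6 | O=C1[C@H]2C=C(C)[C@@H](C1(OC)OC)C(C)(C)[C@@H]2O[C@@H](C)c3ccccc3 | intermediate
8 | 1-bromobut-2-yne | CC#CCBr | starting material
9 | 2-(buta-2,3-dien-2-yl)-3,3-dimethoxy-5,8,8-trimethyl-7-[(1S)-1-phenylethoxy]bicyclo[2.2.2]oct-5-en-2-ol, allenyl syn to C5=C6 | C=C=C(C)[C@@]1(O)[C@H]2C=C(C)[C@@H](C1(OC)OC)C(C)(C)[C@@H]2O[C@@H](C)c3ccccc3 | intermediate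
10 | potassium alkoxide of 9 (not isolated) | C=C=C(C)[C@@]1([O-])[C@H]2C=C(C)[C@@H](C1(OC)OC)C(C)(C)[C@@H]2O[C@@H](C)c3ccccc3.[K+] | intermediate
11 | potassium dienolate of the cis-decalin, O on C7 (not isolated) | C=C1C(C)=C([O-])C(OC)(OC)[C@H]2C(C)(C)[C@H](O[C@@H](C)c3ccccc3)C=C[C@@]12C.[K+] | intermediate
12 | 6,6-dimethoxy-3β-[(1S)-1-phenylethoxy]-5β-drima-1,7,9(11)-trien-7-yl triflate | C=C1C(C)=C(OS(=O)(=O)C(F)(F)F)C(OC)(OC)[C@H]2C(C)(C)[C@H](O[C@@H](C)c3ccccc3)C=C[C@@]12C | intermediate
13 | 6,6-dimethoxy-3β-[(1S)-1-phenylethoxy]-5β-drima-1,7,9(11)-triene | C=C1C(C)=CC(OC)(OC)[C@H]2C(C)(C)[C@H](O[C@@H](C)c3ccccc3)C=C[C@@]12C | intermediate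
14 | 3β-[(1S)-1-phenylethoxy]-5β-drima-1,7,9(11)-trien-6-one (cis-fused, not isolated) | CC1=CC(=O)[C@H]2C(C)(C)[C@H](O[C@@H](C)c3ccccc3)C=C[C@@]2(C)C1=C | intermediate
15 | 3β-[(1S)-1-phenylethoxy]-5α-drima-1,7,9(11)-trien-6-one (trans-fused) | CC1=CC(=O)[C@@H]2C(C)(C)[C@H](O[C@@H](C)c3ccccc3)C=C[C@@]2(C)C1=C | intermediate
16 | 3β-[(1S)-1-phenylethoxy]-5α-drima-1,7,9(11)-trien-6β-ol | CC1=C[C@H](O)[C@@H]2C(C)(C)[C@H](O[C@@H](C)c3ccccc3)C=C[C@@]2(C)C1=C | intermediate
17 | 11-(9-borabicyclo[3.3.1]nonan-9-yl)-3β-[(1S)-1-phenylethoxy]drima-1,7-dien-6β-ol (not isolated) | CC1=C[C@H](O)[C@@H]2C(C)(C)[C@H](O[C@@H](C)c3ccccc3)C=C[C@@]2(C)[C@@H]1CB1C2CCCC1CCC2 | intermediate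
18 | 3β-[(1S)-1-phenylethoxy]drima-1,7-diene-6β,11-diol | CC1=C[C@H](O)[C@@H]2C(C)(C)[C@H](O[C@@H](C)c3ccccc3)C=C[C@@]2(C)[C@@H]1CO | intermediate
19 | 11-(tert-butyldimethylsilyloxy)-3β-[(1S)-1-phenylethoxy]drima-1,7-dien-6β-ol | CC1=C[C@H](O)[C@@H]2C(C)(C)[C@H](O[C@@H](C)c3ccccc3)C=C[C@@]2(C)[C@@H]1CO[Si](C)(C)C(C)(C)C | intermediate
20 | 11-(tert-butyldimethylsilyloxy)drim-7-ene-3β,6β-diol | CC1=C[C@H](O)[C@@H]2C(C)(C)[C@H](O)CC[C@@]2(C)[C@@H]1CO[Si](C)(C)C(C)(C)C | intermediate
21 | 11-(tert-butyldimethylsilyloxy)drim-7-ene-3,6-dione | CC1=CC(=O)[C@@H]2C(C)(C)C(=O)CC[C@@]2(C)[C@@H]1CO[Si](C)(C)C(C)(C)C | intermediate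
22 | 3α-hydroxy-11-(tert-butyldimethylsilyloxy)drim-7-en-6-one (not isolated) | CC1=CC(=O)[C@@H]2C(C)(C)[C@@H](O)CC[C@@]2(C)[C@@H]1CO[Si](C)(C)C(C)(C)C | intermediate
23 | 11-(tert-butyldimethylsilyloxy)drim-7-ene-3α,6β-diol | CC1=C[C@H](O)[C@@H]2C(C)(C)[C@@H](O)CC[C@@]2(C)[C@@H]1CO[Si](C)(C)C(C)(C)C | intermediate
24 | drim-7-ene-3α,6β,11-triol | CC1=C[C@H](O)[C@@H]2C(C)(C)[C@@H](O)CC[C@@]2(C)[C@@H]1CO | intermediate
25 | umbelliferone (7-hydroxycoumarin) | Oc1ccc2ccc(=O)oc2c1 | starting material
26 | 7-[(3α,6β-dihydroxydrim-7-en-11-yl)oxy]-2H-chromen-2-one | CC1=C[C@H](O)[C@@H]2C(C)(C)[C@@H](O)CC[C@@]2(C)[C@@H]1COc1ccc2ccc(=O)oc2c1 | intermediate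
27 | ferocaulidin | CC1=CC(=O)[C@@H]2C(C)(C)[C@@H](O)CC[C@@]2(C)[C@@H]1COc1ccc2ccc(=O)oc2c1 | target

**Totals and risks**

Total step count: 16. Longest linear sequence: 16 steps (1 → 27); 2, 5, 8 and 25 enter as building blocks.

Steps most likely to fail:

1. Step 3. The β,β-disubstituted enol ether may add too slowly, so that methanolysis of the enol ether or self-condensation of the dienone consumes the partners, and the auxiliary may discriminate the diene faces poorly. The fallback sets out from 5 (with 4) and comes back at 7 by separating oxidation from cycloaddition. 5 is oxidised alone (PhI(OAc)2, MeOH, −20 °C) and dienone 6 is isolated by cold work-up; its C4 methyl sits on the double bond that would act as dienophile in self-dimerisation, so it should persist. 6 is then combined with 4 in an aprotic medium under high pressure (CH2Cl2, about 10 kbar, rt), with no methanol, acid or oxidant present. This makes no new compound (F0). The diastereomers are separated as before.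

2. Step 5. The hindered tertiary alkoxide may fragment by retro-addition (loss of the allenyl/propargyl anion), or base may isomerise the allene, faster than the [3,3] shift; sulfonylation may also go to carbon. The fallback sets out from 9 and comes back at 12 through a neutral, thermal rearrangement. 9 is silylated (TMSOTf, 2,6-lutidine, CH2Cl2, −78 °C) to the trimethylsilyl ether F1. Heating F1 in degassed o-dichlorobenzene (about 200 °C, sealed tube) should effect the siloxy-Cope rearrangement, with no alkoxide present, to the silyl dienol ether F2. MeLi (THF, 0 °C) cleaves the Si–O bond to the lithium dienolate F3, which is trapped with PhNTf2 to give 12.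

3. Step 11. On palladium the C7=C8 bond may be reduced or migrate, and the allylic C–O bonds at C3 or C6 may be hydrogenolysed before the C1=C2 bond is saturated. The fallback sets out from 19 and comes back at 20 in two non-catalytic reductions. Diimide (2-nitrobenzenesulfonyl hydrazide, Et3N, CH2Cl2, rt) reduces only the disubstituted C1=C2 bond and cannot cleave C–O bonds, giving the saturated ether F4. Lithium di-tert-butylbiphenylide (THF, −78 °C) then cleaves the benzylic C–O bond by electron transfer, leaving the isolated trisubstituted alkene and the silyl ether, to give 20.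

**Further compounds**

F0 | step 3 | none | none
F1 | step 5 | trimethylsilyl ether of carbinol 9 | C=C=C(C)[C@@]1(O[Si](C)(C)C)[C@H]2C=C(C)[C@@H](C1(OC)OC)C(C)(C)[C@@H]2O[C@@H](C)c3ccccc3
F2 | step 5 | 6,6-dimethoxy-3β-[(1S)-1-phenylethoxy]-7-(trimethylsilyloxy)-5β-drima-1,7,9(11)-triene | C=C1C(C)=C(O[Si](C)(C)C)C(OC)(OC)[C@H]2C(C)(C)[C@H](O[C@@H](C)c3ccccc3)C=C[C@@]12C
F3 | step 5 | lithium dienolate of the cis-decalin, O on C7 | C=C1C(C)=C([O-])C(OC)(OC)[C@H]2C(C)(C)[C@H](O[C@@H](C)c3ccccc3)C=C[C@@]12C.[Li+]
F4 | step 11 | 11-(tert-butyldimethylsilyloxy)-3β-[(1S)-1-phenylethoxy]drim-7-en-6β-ol | CC1=C[C@H](O)[C@@H]2C(C)(C)[C@H](O[C@@H](C)c3ccccc3)CC[C@@]2(C)[C@@H]1CO[Si](C)(C)C(C)(C)C
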